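**Plan** (target ring numbering: C1 = CH bearing the propanoic acid chain, C2 = quaternary C, C3 = CHCH3, C4 and C5 = CH2, C6 = C=CMe2)
Cuts: C4=C5 and a chain C=C are put back (diimide) and the chain is cut to a propenyl group (cross-metathesis). The indole C3–CH2 bond is cut to indole plus an acid chloride, so the arm on C2 becomes CO2H. C2–C3 is then cut by a retro-Ireland–Claisen step to a δ-lactone.
Further cuts: the two cis propenyl groups of the lactone are tied into one CH=CH bridge (retro ring-opening metathesis). The ring oxygen is removed (retro Baeyer–Villiger), and the norbornenone is cut to 6,6-dimethylfulvene plus a ketene equivalent (Diels–Alder).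
Enabling feature: O=C–C2–C3–C4=C5 is a γ,δ-unsaturated acid. C5 lies next to C6=CMe2, so a temporary lactone ring O–C5–C6–C1–C2–C(=O) holds a propenyl group (future C4, C3 and the C3 methyl) on C5, and allylic strain from the isopropylidene group keeps it axial over the enolate carbon C2.
Forward order of rings: bicyclo[2.2.1]heptene, then 2-oxabicyclo[3.2.1]octene, then monocyclic δ-lactone, then cyclohexene (lactone traded for carbocycle). The indole is then joined and the chain completed.
Stereochemistry: one catalytic asymmetric Diels–Alder reaction sets the two bridgeheads, which become C1 and the lactone carbinol C5. The [3,3] shift consumes the carbinol centre and relays it to C2 and, through the E-alkene geometry, to C3.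

Key step: step 7

Assumption: compounds 1, 2, 9, 15 and 20 are taken as commercial. Compound 10 is drawn as the E,E isomer and 11 as the epimer expected from alkylation anti to the neighbouring propenyl group; both C3 epimers of 11 give the same ketene acetal 12.

Step 1
Reactants: 1 6,6-dimethylfulvene; 2 3-acryloyl-1,3-oxazolidin-2-one
Product: 3 3-{[(1R,2R,4R)-7-(propan-2-ylidene)bicyclo[2.2.1]hept-5-en-2-yl]carbonyl}-1,3-oxazolidin-2-one (endo adduct)
Conditions: [Cu((R,R)-t-Bu-box)](SbF6)2 (10 mol %), 1 (2 equiv), CH2Cl2, −20 °C; chromatography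
Reagents that add atoms: none
Why: Catalytic asymmetric Diels–Alder reaction in which the planar, symmetric fulvene ring acts as the diene (no regiochemical issue, methyl groups in the ring plane); the square-planar divalent copper chelate of the s-cis acrylimide leaves one alkene face open, so endo addition should set all three ring stereocentres as R, and any exo adduct is removed because it would lead to the enantiomer of 6.

Step 2
Reactants: 3 endo imide
Product: 4 (1R,2R,4R)-7-(propan-2-ylidene)bicyclo[2.2.1]hept-5-ene-2-carboxylic acid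
Conditions: LiOH, 30 % H2O2, THF/H2O, 0 °C; Na2SO3; 1 M HCl
Reagents that add atoms: hydrogen peroxide OO
Why: Hydroperoxide cleavage of an N-acyl oxazolidinone attacks only the exocyclic carbonyl group, and the basic peroxide leaves the unactivated alkenes and all stereocentres untouched.

Step 3
Reactants: 4 endo acid
Product: 6 (1S,4R)-7-(propan-2-ylidene)bicyclo[2.2.1]hept-5-en-2-one, via hydroperoxy acid 5 (not isolated)
Conditions: LiN(i-Pr)2 (LDA, 2.2 equiv), THF, 0 °C; O2, −78 °C; 1 M HCl; TsOH (cat.), CH2Cl2, rt
Reagents that add atoms: dioxygen O=O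
Why: Oxidative decarboxylation of a carboxylic acid dianion, in which enolate oxygenation gives the α-hydroperoxy acid that fragments to ketone, CO2 and water; the acrylimide has thus served as a ketene equivalent, ground-state oxygen does not touch the alkenes, and both bridgeheads are retained (the descriptor at C1 changes only through priorities).

Step 4
Reactants: 6 norbornenone
Product: 8 (1S,5R)-8-(propan-2-ylidene)-2-oxabicyclo[3.2.1]oct-6-en-3-one, via hydroxy acid 7 (not isolated)
Conditions: 30 % H2O2, NaOH, MeOH/H2O, 0 °C; cold 1 M HCl to pH 5, EtOAc; DCC, DMAP (cat.), CH2Cl2, 0 °C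
Reagents that add atoms: hydrogen peroxide OO; sodium hydroxide [Na+].[OH-] (its oxygen stays only in 7)
Why: Baeyer–Villiger oxidation with nucleophilic alkaline peroxide, made possible by the strain of the norbornenone, spares the electron-rich alkenes that a peracid would epoxidise; the doubly allylic bridgehead migrates with retention, hydroxide opens the first-formed lactone, and neutral carbodiimide lactonisation closes it again.

Step 5
Reactants: 8 bridged lactone; 9 (E)-but-2-ene
Product: 10 (4R,6S)-4,6-di[(E)-prop-1-en-1-yl]-5-(propan-2-ylidene)oxan-2-one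
Conditions: second-generation Grubbs catalyst RuCl2(=CHPh)(PCy3)(SIMes) (3 mol %), 9 (excess, condensed), CH2Cl2, rt, sealed vessel
Reagents that add atoms: none
Why: Ring-opening cross-metathesis is driven by strain release of the bicyclo[3.2.1]octene; excess butene caps both ends as propenyl groups, the tetrasubstituted alkene is inert, the two groups must be cis because they were one bridge, and secondary metathesis should move them towards the E geometry.

Step 6
Reactants: 10 dipropenyl lactone
Product: 11 (3S,4S,6S)-3-methyl-4,6-di[(E)-prop-1-en-1-yl]-5-(propan-2-ylidene)oxan-2-one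
Conditions: LiN(i-Pr)2 (LDA, 1.05 equiv), THF, −78 °C; MeI, DMPU, −78 to −40 °C
Reagents that add atoms: iodomethane CI
Why: Kinetic lactone enolate alkylation kept cold so that the enolate does not rearrange; the methyl group is expected anti to the neighbouring propenyl group, and this centre is erased again in step 7.

Step 7
Reactants: 11 α-methyl lactone
Product: 14 (1R,2R,6R)-1,2-dimethyl-5-(propan-2-ylidene)-6-[(E)-prop-1-en-1-yl]cyclohex-3-ene-1-carboxylic acid, via silyl ketene acetal 12 (not isolated), via silyl ester 13 (not isolated)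
Conditions: LiN(i-Pr)2 (LDA), THF, −78 °C; TBSCl, DMPU, −78 °C to rt; toluene, 110 °C; AcOH/THF/H2O, rt; base extraction
Reagents that add atoms: tert-butyldimethylsilyl chloride CC(C)(C)[Si](C)(C)Cl (silyl group of 12 and 13 only)
Why: Kinetic enolisation and O-silylation turn the lactone into the cyclic silyl ketene acetal 12, whose C=C(OSi)–O–CH–CH=CH array undergoes a concerted suprafacial [3,3] sigmatropic shift that makes the C2–C3 bond of the target ring while the C5–O bond breaks, so the oxygen helper leaves the ring carbon in the same event. The closest known reaction type is the Ireland–Claisen ring contraction of 6-alkenyl δ-lactone silyl ketene acetals to cyclohex-3-ene-1-carboxylic acids. The carbocycle is closed by lactone-to-carbocycle ring contraction (six-membered ring to six-membered ring), and because only two atoms tether the enolate carbon to the carbinol carbon the pericyclic array must be boat-like. The quaternary centre is controlled by the carbinol stereocentre: the propenyl group can reach only the ketene acetal face on which it stands, which is also the face carrying the neighbouring propenyl group, so the new C–C bond forms cis and the carboxyl group ends trans to that group. The CHCH3 centre is controlled by the E geometry of the migrating alkene, which in the boat array places the methyl group cis to the carboxyl group. The step needs migration of one propenyl group only and of its E isomer only: the second propenyl group is not part of an allyl vinyl ether, the path through the isopropylidene C=C would give a cyclobutane, a Z-propenyl group would drive its methyl into the ring so that its lactone should return unchanged and be separated from acid 14 by base extraction, and allylic strain from the isopropylidene methyl group keeps the migrating group axial.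

Step 8
Reactants: 14 Claisen acid; 15 indole
Product: 18 1H-indol-3-yl{(1R,2R,6R)-1,2-dimethyl-5-(propan-2-ylidene)-6-[(E)-prop-1-en-1-yl]cyclohex-3-en-1-yl}methanone, via acid chloride 16 (not isolated), via indol-1-ylmagnesium bromide 17 (not isolated)
Conditions: 14, 1-chloro-N,N,2-trimethylprop-1-en-1-amine, CH2Cl2, 0 °C to rt; separately 15 (2 equiv), EtMgBr, Et2O/CH2Cl2, 0 °C; combine, rt
Reagents that add atoms: 1-chloro-N,N,2-trimethylprop-1-en-1-amine CC(C)=C(Cl)N(C)C (Cl of 16 only); ethylmagnesium bromide CC[Mg]Br (MgBr of 17 only)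
Why: Neutral acid chloride formation (no α-hydrogen, hence no ketene, and no HCl to attack the diene) is followed by C3-selective acylation of the indole magnesium salt, a reaction type established for tertiary acyl chlorides; no stereocentre is touched.

Step 9
Reactants: 18 3-acylindole
Product: 19 3-({(1R,2R,6S)-1,2-dimethyl-5-(propan-2-ylidene)-6-[(E)-prop-1-en-1-yl]cyclohex-3-en-1-yl}methyl)-1H-indole
Conditions: LiAlH4, 1,4-dioxane, reflux; H2O, 15 % NaOH
Reagents that add atoms: none
Why: Hydride reduction of an N–H 3-acylindole runs past the carbinol because the indolyl anion expels the aluminate to give a 3-alkylidene-3H-indole that takes up a second hydride; the C=C bonds are inert to LiAlH4, and the descriptor at C6 changes only through priorities.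

Step 10
Reactants: 19 3-alkylindole; 20 acrylic acid
Product: 21 (2E)-3-[(1S,5R,6R)-6-(1H-indol-3-ylmethyl)-5,6-dimethyl-2-(propan-2-ylidene)cyclohex-3-en-1-yl]prop-2-enoic acid
Conditions: second-generation Hoveyda–Grubbs catalyst RuCl2(=CH-C6H4-2-O-i-Pr)(SIMes) (10 mol %), 20 (5 equiv), CH2Cl2, 40 °C
Reagents that add atoms: none
Why: Olefin cross-metathesis with an electron-poor partner exchanges =CHCH3 for =CHCO2H with E selectivity; only the acyclic propenyl group is active because the ring alkene is unstrained and the isopropylidene group is tetrasubstituted, and loss of propene drives the exchange.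

Step 11
Reactants: 21 dienyl enoic acid
Product: 22 suaveolindole, 3-[(1S,2R,3R)-2-(1H-indol-3-ylmethyl)-2,3-dimethyl-6-(propan-2-ylidene)cyclohexyl]propanoic acid
Conditions: TsNHNH2 (excess), NaOAc, DME/H2O, reflux
Reagents that add atoms: none
Why: Diimide reduction transfers H2 in a concerted syn fashion to the two disubstituted C=C bonds; the crowded tetrasubstituted isopropylidene group and the indole ring should not react, the diene is locked s-trans so only 1,2-addition is possible, and no stereocentre is formed or disturbed.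

**Compound list**
1 | 6,6-dimethylfulvene | CC(C)=C1C=CC=C1 | starting material
2 | 3-acryloyl-1,3-oxazolidin-2-one | C=CC(=O)N1CCOC1=O | starting material
3 | 3-{[(1R,2R,4R)-7-(propan-2-ylidene)bicyclo[2.2.1]hept-5-en-2-yl]carbonyl}-1,3-oxazolidin-2-one | O=C(N1CCOC1=O)[C@@H]1C[C@@H]2C=C[C@H]1C2=C(C)C | intermediate
4 | (1R,2R,4R)-7-(propan-2-ylidene)bicyclo[2.2.1]hept-5-ene-2-carboxylic acid | OC(=O)[C@@H]1C[C@@H]2C=C[C@H]1C2=C(C)C | intermediate
5 | (1S,2S,4R)-2-hydroperoxy-7-(propan-2-ylidene)bicyclo[2.2.1]hept-5-ene-2-carboxylic acid (exo OOH) | OC(=O)[C@]1(OO)C[C@@H]2C=C[C@H]1C2=C(C)C | intermediate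
6 | (1S,4R)-7-(propan-2-ylidene)bicyclo[2.2.1]hept-5-en-2-one | O=C1C[C@@H]2C=C[C@H]1C2=C(C)C | intermediate
7 | [(1R,4S)-4-hydroxy-5-(propan-2-ylidene)cyclopent-2-en-1-yl]acetic acid | OC(=O)C[C@@H]1C=C[C@H](O)C1=C(C)C | intermediate
8 | (1S,5R)-8-(propan-2-ylidene)-2-oxabicyclo[3.2.1]oct-6-en-3-one | O=C1C[C@@H]2C=C[C@H](O1)C2=C(C)C | intermediate
9 | (E)-but-2-ene | C/C=C/C | starting material
10 | (4R,6S)-4,6-di[(E)-prop-1-en-1-yl]-5-(propan-2-ylidene)oxan-2-one | O=C1C[C@H](/C=C/C)C(=C(C)C)[C@H](/C=C/C)O1 | intermediate
11 | (3S,4S,6S)-3-methyl-4,6-di[(E)-prop-1-en-1-yl]-5-(propan-2-ylidene)oxan-2-one | O=C1[C@@H](C)[C@H](/C=C/C)C(=C(C)C)[C@H](/C=C/C)O1 | intermediate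
12 | tert-butyl(dimethyl){[(2S,4R)-5-methyl-2,4-di[(E)-prop-1-en-1-yl]-3-(propan-2-ylidene)-3,4-dihydro-2H-pyran-6-yl]oxy}silane | CC1=C(O[Si](C)(C)C(C)(C)C)O[C@@H](/C=C/C)C(=C(C)C)[C@H]1/C=C/C | intermediate
13 | tert-butyl(dimethyl)silyl (1R,2R,6R)-1,2-dimethyl-5-(propan-2-ylidene)-6-[(E)-prop-1-en-1-yl]cyclohex-3-ene-1-carboxylate | CC(C)=C1C=C[C@@H](C)[C@@](C)(C(=O)O[Si](C)(C)C(C)(C)C)[C@@H]1/C=C/C | intermediate
14 | (1R,2R,6R)-1,2-dimethyl-5-(propan-2-ylidene)-6-[(E)-prop-1-en-1-yl]cyclohex-3-ene-1-carboxylic acid | CC(C)=C1C=C[C@@H](C)[C@@](C)(C(=O)O)[C@@H]1/C=C/C | intermediate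
15 | indole | c1ccc2[nH]ccc2c1 | starting material
16 | (1R,2R,6R)-1,2-dimethyl-5-(propan-2-ylidene)-6-[(E)-prop-1-en-1-yl]cyclohex-3-ene-1-carbonyl chloride | CC(C)=C1C=C[C@@H](C)[C@@](C)(C(=O)Cl)[C@@H]1/C=C/C | intermediate
17 | indol-1-ylmagnesium bromide | Br[Mg]n1ccc2ccccc12 | intermediate
18 | 1H-indol-3-yl{(1R,2R,6R)-1,2-dimethyl-5-(propan-2-ylidene)-6-[(E)-prop-1-en-1-yl]cyclohex-3-en-1-yl}methanone | CC(C)=C1C=C[C@@H](C)[C@@](C)(C(=O)c2c[nH]c3ccccc23)[C@@H]1/C=C/C | intermediate
19 | 3-({(1R,2R,6S)-1,2-dimethyl-5-(propan-2-ylidene)-6-[(E)-prop-1-en-1-yl]cyclohex-3-en-1-yl}methyl)-1H-indole | CC(C)=C1C=C[C@@H](C)[C@@](C)(Cc2c[nH]c3ccccc23)[C@@H]1/C=C/C | intermediate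
20 | acrylic acid | C=CC(=O)O | starting material
21 | (2E)-3-[(1S,5R,6R)-6-(1H-indol-3-ylmethyl)-5,6-dimethyl-2-(propan-2-ylidene)cyclohex-3-en-1-yl]prop-2-enoic acid | CC(C)=C1C=C[C@@H](C)[C@@](C)(Cc2c[nH]c3ccccc23)[C@@H]1/C=C/C(=O)O | intermediate
22 | suaveolindole, 3-[(1S,2R,3R)-2-(1H-indol-3-ylmethyl)-2,3-dimethyl-6-(propan-2-ylidene)cyclohexyl]propanoic acid | CC(C)=C1CC[C@@H](C)[C@@](C)(Cc2c[nH]c3ccccc23)[C@@H]1CCC(=O)O | target

Total step count: 11. Longest linear sequence: 11 steps (from 1 to 22).

**Steps most likely to fail**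

Step 4. The doubly allylic C–O bond of hydroxy acid 7 and of the strained lactone 8 may ionise. That would lead to allylic transposition of the lactone or to loss of water or carboxylate towards a fulvene.
The fallback sets out from 6 and comes back at 10. Ketone 6 is first opened with 9 and the second-generation Grubbs catalyst to (2S,4R)-2,4-di[(E)-prop-1-en-1-yl]-3-(propan-2-ylidene)cyclopentan-1-one F1. This unstrained ketone is then oxidised with bis(trimethylsilyl) peroxide and catalytic TMSOTf at low temperature, a Baeyer–Villiger variant that spares alkenes. The doubly allylic CH migrates with retention and gives 10 directly, so neither 7 nor 8 is ever made.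

Step 8. Attack of the indole salt on the very crowded acyl chloride may be too slow, so that hydrolysis on work-up or N-acylation takes over.
The fallback sets out from 14 and comes back at 19. LiAlH4 reduces 14 to [(1R,2R,6R)-1,2-dimethyl-5-(propan-2-ylidene)-6-[(E)-prop-1-en-1-yl]cyclohex-3-en-1-yl]methanol F2. Dess–Martin periodinane then gives (1R,2R,6R)-1,2-dimethyl-5-(propan-2-ylidene)-6-[(E)-prop-1-en-1-yl]cyclohex-3-ene-1-carbaldehyde F3. The magnesium salt 17 adds to the less shielded formyl group to give 1H-indol-3-yl{(1R,2R,6R)-1,2-dimethyl-5-(propan-2-ylidene)-6-[(E)-prop-1-en-1-yl]cyclohex-3-en-1-yl}methanol F4 (either carbinol epimer serves). LiAlH4 in refluxing dioxane removes the hydroxyl group by the same alkylideneindolenine pathway and gives 19.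

Step 10. The ruthenium alkylidene at the ring-bound carbon, flanked by the quaternary centre, may form too slowly, so that the catalyst decays before exchange with acrylic acid.
The fallback sets out from 19 and comes back at 22. Ethenolysis (ethylene, second-generation Hoveyda–Grubbs catalyst) needs only attack of the small methylidene at the outer alkene carbon. It gives 3-{[(1R,2R,6S)-6-ethenyl-1,2-dimethyl-5-(propan-2-ylidene)cyclohex-3-en-1-yl]methyl}-1H-indole F5. Linear-selective hydroformylation of the terminal vinyl group (Rh(acac)(CO)2, Xantphos, CO/H2) supplies the third chain carbon and gives 3-[(1S,5R,6R)-6-(1H-indol-3-ylmethyl)-5,6-dimethyl-2-(propan-2-ylidene)cyclohex-3-en-1-yl]propanal F6. Ag2O/NaOH oxidises it to 3-[(1S,5R,6R)-6-(1H-indol-3-ylmethyl)-5,6-dimethyl-2-(propan-2-ylidene)cyclohex-3-en-1-yl]propanoic acid F7. Diimide under the conditions of step 11 then saturates the ring alkene to give 22.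

**Further compounds**
F1 | step 4 | (2S,4R)-2,4-di[(E)-prop-1-en-1-yl]-3-(propan-2-ylidene)cyclopentan-1-one | O=C1C[C@H](/C=C/C)C(=C(C)C)[C@@H]1/C=C/C
F2 | step 8 | [(1R,2R,6R)-1,2-dimethyl-5-(propan-2-ylidene)-6-[(E)-prop-1-en-1-yl]cyclohex-3-en-1-yl]methanol | CC(C)=C1C=C[C@@H](C)[C@@](C)(CO)[C@@H]1/C=C/C
F3 | step 8 | (1R,2R,6R)-1,2-dimethyl-5-(propan-2-ylidene)-6-[(E)-prop-1-en-1-yl]cyclohex-3-ene-1-carbaldehyde | CC(C)=C1C=C[C@@H](C)[C@@](C)(C=O)[C@@H]1/C=C/C
F4 | step 8 | 1H-indol-3-yl{(1R,2R,6R)-1,2-dimethyl-5-(propan-2-ylidene)-6-[(E)-prop-1-en-1-yl]cyclohex-3-en-1-yl}methanol (carbinol centre undefined) | CC(C)=C1C=C[C@@H](C)[C@@](C)(C(O)c2c[nH]c3ccccc23)[C@@H]1/C=C/C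
F5 | step 10 | 3-{[(1R,2R,6S)-6-ethenyl-1,2-dimethyl-5-(propan-2-ylidene)cyclohex-3-en-1-yl]methyl}-1H-indole | CC(C)=C1C=C[C@@H](C)[C@@](C)(Cc2c[nH]c3ccccc23)[C@@H]1C=C
F6 | step 10 | 3-[(1S,5R,6R)-6-(1H-indol-3-ylmethyl)-5,6-dimethyl-2-(propan-2-ylidene)cyclohex-3-en-1-yl]propanal | CC(C)=C1C=C[C@@H](C)[C@@](C)(Cc2c[nH]c3ccccc23)[C@@H]1CCC=O
F7 | step 10 | 3-[(1S,5R,6R)-6-(1H-indol-3-ylmethyl)-5,6-dimethyl-2-(propan-2-ylidene)cyclohex-3-en-1-yl]propanoic acid | CC(C)=C1C=C[C@@H](C)[C@@](C)(Cc2c[nH]c3ccccc23)[C@@H]1CCC(=O)O
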